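**Plan**

1. Retrosynthetic cuts:
   - (a) The C5–C(vinyl) bond of the stilbene (Suzuki–Miyaura).
   - (b) O1–C7a of the dihydrofuran ring. It is reopened by putting a carbonyl carbon back between O1 and C7a, which gives a six-membered δ-lactone (3,4-dihydroisocoumarin).
   - (c) C2–C3 together with the lactone C–O bond (anhydride–aldehyde annulation).
2. Enabling feature: C7a of ring A lies between C7 (OMe) and C3a (side chain). A carboxyl on C7a is therefore a di-ortho-substituted, ortho-methoxy benzoate, the class that gives up CO2 to divalent palladium on mild heating. Together with the C3 carboxyl, the same group makes ring A an enolisable homophthalic anhydride.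
3. Forward order: ring A anhydride + MOM-vanillin (ring B) → δ-lactone with C2 and C3 set → C3 carboxyl reduced and silylated → lactone opened → carbonyl carbon expelled as CO2 with closure of the five-membered ring → borylation of C5–H (the only arene C–H without an ortho neighbour) → coupling with the ring C vinyl iodide → one acidic deprotection.
4. Stereochemistry: C2 and C3 both come from the organocatalytic annulation (catalyst-controlled face at C2, trans through the aldol–lactonisation). No later step breaks a bond at either centre. The E alkene comes from the Takai olefination and a stereoretentive coupling.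

Key step: step 8

Remark on numbering: O1, C2, C3, C3a, C4–C7 and C7a are the atoms of the 2,3-dihydrobenzofuran of the target. Ring A is its benzo ring, ring B the guaiacyl ring, ring C the resorcinol ring.

Assumption: the squaramide made from 9-amino(9-deoxy)epiquinine and 3,5-bis(trifluoromethyl)aniline is taken to give the (3R,4R) acid. If the sense of induction is the opposite, the quinidine-derived pseudoenantiomer is used.

**Step 1**
Reactants: 1 2-methoxy-6-methylbenzoic acid
Product: 3 2-(carboxymethyl)-6-methoxybenzoic acid, via dilithio dianion 2 (not isolated)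
Conditions: LDA (commercial solution, 2.3 equiv), THF, −78 to 0 °C; CO2 (gas), −78 °C; aq. HCl
Reagents that add atoms: carbon dioxide, O=C=O
Why: Lateral lithiation of the toluic acid to its carboxylate/benzyl dianion with a non-nucleophilic amide base, followed by carboxylation, is the standard entry to homophthalic acids and spares the ortho-methoxy group.

**Step 2**
Reactants: 3 2-(carboxymethyl)-6-methoxybenzoic acid
Product: 4 8-methoxy-1H-isochromene-1,3(4H)-dione (3-methoxyhomophthalic anhydride)
Conditions: Ac2O, toluene, 110 °C
Reagents that add atoms: none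
Why: Cyclodehydration of the 1,5-diacid by anhydride exchange with Ac2O closes the six-membered homophthalic anhydride without touching the aryl methyl ether.

**Step 3**
Reactants: 5 vanillin (4-hydroxy-3-methoxybenzaldehyde)
Product: 6 3-methoxy-4-(methoxymethoxy)benzaldehyde
Conditions: MOMCl, iPr2NEt, CH2Cl2, 0 °C to rt
Reagents that add atoms: chloromethyl methyl ether, COCCl
Why: Williamson-type O-alkylation of the phenol gives an acetal protecting group that should withstand borane, hydroxide, the oxidative palladium step and both boron-based steps.

**Step 4**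
Reactants: 4 8-methoxy-1H-isochromene-1,3(4H)-dione; 6 3-methoxy-4-(methoxymethoxy)benzaldehyde
Product: 7 (3R,4R)-8-methoxy-3-[3-methoxy-4-(methoxymethoxy)phenyl]-1-oxo-3,4-dihydro-1H-isochromene-4-carboxylic acid (trans)
Conditions: quinine-derived squaramide (5 mol %), MTBE, −15 °C; extractive isolation of the acid
Reagents that add atoms: none
Why: In this formal [4+2] cycloaddition (aldol–lactonisation) of an enolisable homophthalic anhydride with an aromatic aldehyde, the quinuclidine of the bifunctional catalyst generates the enolate, the squaramide binds the aldehyde and fixes the face attacked (C3 of the lactone, later C2), and lactonisation of the aldolate onto the aryl carbonyl gives the trans acid (C4 of the lactone, later C3).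

**Step 5**
Reactants: 7 (3R,4R)-lactone acid
Product: 8 (3R,4S)-4-(hydroxymethyl)-8-methoxy-3-[3-methoxy-4-(methoxymethoxy)phenyl]-3,4-dihydro-1H-isochromen-1-one
Conditions: BH3·SMe2, THF, 0 °C to rt; H2O
Reagents that add atoms: none
Why: Chemoselective borane reduction takes a free carboxylic acid through its acyloxyborane far faster than it attacks an aryl lactone, an acetal or an aryl ether, so only the C4 carboxyl should become the primary alcohol and neither stereocentre is touched (the descriptor at C4 changes only through the priority rules).

**Step 6**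
Reactants: 8 (3R,4S)-hydroxymethyl lactone
Product: 9 (3R,4S)-4-({[tert-butyl(dimethyl)silyl]oxy}methyl)-8-methoxy-3-[3-methoxy-4-(methoxymethoxy)phenyl]-3,4-dihydro-1H-isochromen-1-one
Conditions: TBSCl, imidazole, DMF, 0 °C to rt
Reagents that add atoms: tert-butyldimethylsilyl chloride, CC(C)(C)[Si](C)(C)Cl
Why: Standard silylation of the only free hydroxyl group masks the primary oxygen, which would otherwise compete with the secondary oxygen for C7a in step 8.

**Step 7**
Reactants: 9 (3R,4S)-silyloxymethyl lactone
Product: 10 potassium 2-{(1R,2S)-3-{[tert-butyl(dimethyl)silyl]oxy}-1-hydroxy-1-[3-methoxy-4-(methoxymethoxy)phenyl]propan-2-yl}-6-methoxybenzoate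
Conditions: KOH (1.05 equiv), THF–H2O, 40 °C; evaporation, azeotropic drying (toluene)
Reagents that add atoms: potassium hydroxide, [K+].[OH-]
Why: Saponification of the δ-lactone by acyl–oxygen cleavage leaves the C–O bond at the carbinol centre intact, and keeping the product as its potassium salt prevents relactonisation.

**Step 8**
Reactants: 10 potassium hydroxy-benzoate
Product: 12 tert-butyl({(2R,3S)-7-methoxy-2-[3-methoxy-4-(methoxymethoxy)phenyl]-2,3-dihydro-1-benzofuran-3-yl}methoxy)dimethylsilane, via oxapalladacycle 11 (not isolated)
Conditions: Pd(O2CCF3)2 (10 mol %), PhI(OAc)2 (1.5 equiv), Li2CO3 (1.5 equiv), DMSO (5 vol %) in 1,4-dioxane, 85 °C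
Reagents that add atoms: none
Why: Proposed new method: the carboxylate of 10 binds Pd(O2CCF3)2 and, being flanked by C7–OMe and by the C3a side chain, is twisted out of the plane of ring A and loses CO2 by ipso-palladation at C7a, after which the carbinol oxygen displaces trifluoroacetate (Li2CO3 takes up the proton) to give the six-membered oxapalladacycle 11, in which palladium stands where the lactone carbonyl carbon of 9 stood. PhI(OAc)2 oxidises 11 to tetravalent palladium, and C(sp2)–O reductive elimination then forms O1–C7a, returns divalent palladium to the cycle and contracts the six-membered metallacycle to the five-membered ring O1–C2–C3–C3a–C7a, a closure at the ipso carbon that amounts to deletion of one ring carbon from the δ-lactone. The closest known reaction types are the decarboxylative palladation of electron-rich di-ortho-substituted benzoic acids that starts the decarboxylative Heck reaction, and the hydroxyl-directed C–H activation/C–O cyclisation of 2-arylethanols (secondary benzylic carbinols included), which runs through the same palladacycle with the same oxidant, so that only the union of the two halves is new. No stereocentre is made and no bond to C2 or C3 is broken, so the (1R,2S) pair of 10 should appear unchanged as the trans (2R,3S) pair of 12. The step needs site selectivity for C7a over C4, the other position ortho to the side chain, which the ipso nature of the decarboxylation secures, and selectivity for the secondary over the primary oxygen, which the silyl group secures, while the chelate favours the alkoxide over acetate in the reductive elimination. The competing β-hydride elimination and protodepalladation should be held back by the rigid chelate, by the fast oxidation and by the carbonate buffer.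

**Step 9**
Reactants: 12 (2R,3S)-dihydrobenzofuran
Product: 13 2-[(2R,3S)-3-({[tert-butyl(dimethyl)silyl]oxy}methyl)-7-methoxy-2-[3-methoxy-4-(methoxymethoxy)phenyl]-2,3-dihydro-1-benzofuran-5-yl]-4,4,5,5-tetramethyl-1,3,2-dioxaborolane
Conditions: [Ir(OMe)(cod)]2 (1.5 mol %), dtbpy (3 mol %), B2pin2 (1.0 equiv), THF, 80 °C
Reagents that add atoms: bis(pinacolato)diboron, CC1(C)OB(OC1(C)C)B1OC(C)(C)C(C)(C)O1
Why: Iridium-catalysed C–H borylation is governed by sterics, and C5–H of ring A is the only aromatic C–H of 12 without an ortho substituent, since C4–H, C6–H and every C–H of ring B have one.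

**Step 10**
Reactants: 14 3,5-dihydroxybenzaldehyde
Product: 15 3,5-bis(methoxymethoxy)benzaldehyde
Conditions: MOMCl (2.5 equiv), iPr2NEt, CH2Cl2, 0 °C to rt
Reagents that add atoms: chloromethyl methyl ether, COCCl
Why: Williamson-type O-alkylation of both phenols gives the same acetal group as on ring B, so that one final operation can remove all of them.

**Step 11**
Reactants: 15 3,5-bis(methoxymethoxy)benzaldehyde
Product: 16 1-[(E)-2-iodoethenyl]-3,5-bis(methoxymethoxy)benzene
Conditions: CrCl2 (6 equiv), CHI3 (2 equiv), THF, 0 °C
Reagents that add atoms: iodoform, IC(I)I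
Why: The Takai olefination, through the geminal dichromium species made from CHI3 and CrCl2, turns aromatic aldehydes into E vinyl iodides under neutral conditions that spare the acetals.

**Step 12**
Reactants: 13 C5 pinacol boronate; 16 (E)-vinyl iodide
Product: 17 tert-butyl({(2R,3S)-5-{(E)-2-[3,5-bis(methoxymethoxy)phenyl]ethenyl}-7-methoxy-2-[3-methoxy-4-(methoxymethoxy)phenyl]-2,3-dihydro-1-benzofuran-3-yl}methoxy)dimethylsilane
Conditions: Pd(dppf)Cl2 (5 mol %), K2CO3, 1,4-dioxane–H2O, 60 °C
Reagents that add atoms: none
Why: The Suzuki–Miyaura coupling of an aryl pinacol boronate with a vinyl iodide proceeds with retention of the alkene geometry and tolerates silyl ethers, acetals and the benzylic ether.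

**Step 13**
Reactants: 17 fully protected gnetofuran A
Product: 18 gnetofuran A, 5-{(E)-2-[(2R,3S)-2-(4-hydroxy-3-methoxyphenyl)-3-(hydroxymethyl)-7-methoxy-2,3-dihydro-1-benzofuran-5-yl]ethenyl}benzene-1,3-diol
Conditions: 3 M aq. HCl, MeOH–THF, 40 °C
Reagents that add atoms: none
Why: Acid-catalysed hydrolysis should cleave the three aryl methoxymethyl acetals and the primary silyl ether in one operation, the mild temperature keeping the benzylic C2–O1 bond closed, and any reversible opening would reclose to the more stable trans isomer under control of the untouched C3.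

**Compound list**

1 | 2-methoxy-6-methylbenzoic acid | COc1cccc(C)c1C(=O)O | starting material
2 | dilithio dianion of 1 (carboxylate and benzylic carbanion) | [Li+].[Li+].COc1cccc([CH2-])c1C(=O)[O-] | intermediate
3 | 2-(carboxymethyl)-6-methoxybenzoic acid | COc1cccc(CC(=O)O)c1C(=O)O | intermediate
4 | 8-methoxy-1H-isochromene-1,3(4H)-dione | COc1cccc2c1C(=O)OC(=O)C2 | intermediate
5 | vanillin | COc1cc(C=O)ccc1O | starting material
6 | 3-methoxy-4-(methoxymethoxy)benzaldehyde | COCOc1ccc(C=O)cc1OC | intermediate
7 | (3R,4R)-8-methoxy-3-[3-methoxy-4-(methoxymethoxy)phenyl]-1-oxo-3,4-dihydro-1H-isochromene-4-carboxylic acid | COc1cc([C@@H]2OC(=O)c3c(OC)cccc3[C@H]2C(=O)O)ccc1OCOC | intermediate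
8 | (3R,4S)-4-(hydroxymethyl)-8-methoxy-3-[3-methoxy-4-(methoxymethoxy)phenyl]-3,4-dihydro-1H-isochromen-1-one | COc1cc([C@@H]2OC(=O)c3c(OC)cccc3[C@H]2CO)ccc1OCOC | intermediate
9 | (3R,4S)-4-({[tert-butyl(dimethyl)silyl]oxy}methyl)-8-methoxy-3-[3-methoxy-4-(methoxymethoxy)phenyl]-3,4-dihydro-1H-isochromen-1-one | COc1cc([C@@H]2OC(=O)c3c(OC)cccc3[C@H]2CO[Si](C)(C)C(C)(C)C)ccc1OCOC | intermediate
10 | potassium 2-{(1R,2S)-3-{[tert-butyl(dimethyl)silyl]oxy}-1-hydroxy-1-[3-methoxy-4-(methoxymethoxy)phenyl]propan-2-yl}-6-methoxybenzoate | COc1cc([C@H](O)[C@H](CO[Si](C)(C)C(C)(C)C)c2cccc(OC)c2C(=O)[O-])ccc1OCOC.[K+] | intermediate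
11 | six-membered oxapalladacycle, palladium bound to C7a and to the carbinol oxygen (DMSO ligands omitted) | COc1cc([C@@H]2O[Pd]c3c(OC)cccc3[C@H]2CO[Si](C)(C)C(C)(C)C)ccc1OCOC | intermediate
12 | tert-butyl({(2R,3S)-7-methoxy-2-[3-methoxy-4-(methoxymethoxy)phenyl]-2,3-dihydro-1-benzofuran-3-yl}methoxy)dimethylsilane | COc1cc([C@@H]2Oc3c(OC)cccc3[C@H]2CO[Si](C)(C)C(C)(C)C)ccc1OCOC | intermediate
13 | C5 pinacol boronate of 12 | COc1cc([C@@H]2Oc3c(OC)cc(B4OC(C)(C)C(C)(C)O4)cc3[C@H]2CO[Si](C)(C)C(C)(C)C)ccc1OCOC | intermediate
14 | 3,5-dihydroxybenzaldehyde | O=Cc1cc(O)cc(O)c1 | starting material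
15 | 3,5-bis(methoxymethoxy)benzaldehyde | COCOc1cc(C=O)cc(OCOC)c1 | intermediate
16 | 1-[(E)-2-iodoethenyl]-3,5-bis(methoxymethoxy)benzene | COCOc1cc(/C=C/I)cc(OCOC)c1 | intermediate
17 | fully protected gnetofuran A (three MOM ethers, one TBS ether), (2R,3S), E | COc1cc([C@@H]2Oc3c(OC)cc(/C=C/c4cc(OCOC)cc(OCOC)c4)cc3[C@H]2CO[Si](C)(C)C(C)(C)C)ccc1OCOC | intermediate
18 | gnetofuran A, (2R,3S), E | COc1cc([C@@H]2Oc3c(OC)cc(/C=C/c4cc(O)cc(O)c4)cc3[C@H]2CO)ccc1O | target

Total step count: 13. Longest linear sequence: 10 (steps 1, 2, 4, 5, 6, 7, 8, 9, 12, 13).

**Steps most likely to fail**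

**Step 8.**
- What may go wrong: protodepalladation of the aryl–palladium species, β-hydride elimination of the palladium alkoxide, or transfer of acetate instead of the alkoxide in the reductive elimination may overtake ring closure.
- Fallback: the carboxyl is kept as the marker of C7a, but the event is split into two known reactions. It sets out from 10. A transition-metal-free decarboxylative iodination (I2, K3PO4, MeCN, 100 °C), known for ortho-methoxybenzoic acids, should give the aryl iodide (1R,2S)-3-{[tert-butyl(dimethyl)silyl]oxy}-2-(2-iodo-3-methoxyphenyl)-1-[3-methoxy-4-(methoxymethoxy)phenyl]propan-1-ol F1. An intramolecular Ullmann-type etherification (CuI, 1,10-phenanthroline, Cs2CO3, toluene, 110 °C) should then close the same O1–C7a bond with both centres untouched. The fallback comes back to the route at 12.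

**Step 4.**
- What may go wrong: the C8 methoxy group hinders the lactonisation and the aldehyde is electron-rich. The aldol step may therefore become reversible and slow, with erosion of facial and trans selectivity.
- Fallback: asymmetric catalysis is replaced by resolution. It sets out from 4 and 6. A DMAP-promoted annulation in CHCl3, followed by base equilibration at C4, should give the racemic trans acid F2. Crystallisation with enantiopure 1-phenylethylamine should give the less soluble 1-phenylethylammonium (3R,4R)-carboxylate F3 (the amine enantiomer is chosen so that this salt crystallises). Acidification comes back to the route at 7.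

**Step 5.**
- What may go wrong: after the reduction, the acyl group may migrate from the secondary to the primary oxygen (translactonisation), or the lactone may be partly over-reduced.
- Fallback: the order of opening and protection is inverted, so that acyl migration no longer matters. It sets out from 7. The crude borane reduction mixture is treated directly with aq. KOH, which opens either lactone isomer to the same potassium dihydroxy carboxylate F4. TBSCl and imidazole then silylate the primary hydroxyl selectively, any silyl ester being lost on work-up with aq. K2CO3. The fallback comes back to the route at 10.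

**Further compounds**

F1 | step 8 | (1R,2S)-3-{[tert-butyl(dimethyl)silyl]oxy}-2-(2-iodo-3-methoxyphenyl)-1-[3-methoxy-4-(methoxymethoxy)phenyl]propan-1-ol | COc1cc([C@H](O)[C@H](CO[Si](C)(C)C(C)(C)C)c2cccc(OC)c2I)ccc1OCOC
F2 | step 4 | racemic trans-8-methoxy-3-[3-methoxy-4-(methoxymethoxy)phenyl]-1-oxo-3,4-dihydro-1H-isochromene-4-carboxylic acid (both enantiomers) | COc1cc([C@@H]2OC(=O)c3c(OC)cccc3[C@H]2C(=O)O)ccc1OCOC.COc1cc([C@H]2OC(=O)c3c(OC)cccc3[C@@H]2C(=O)O)ccc1OCOC
F3 | step 4 | 1-phenylethylammonium (3R,4R)-8-methoxy-3-[3-methoxy-4-(methoxymethoxy)phenyl]-1-oxo-3,4-dihydro-1H-isochromene-4-carboxylate (amine stereochemistry not shown) | COc1cc([C@@H]2OC(=O)c3c(OC)cccc3[C@H]2C(=O)[O-])ccc1OCOC.CC([NH3+])c1ccccc1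
F4 | step 5 | potassium 2-{(1R,2S)-1,3-dihydroxy-1-[3-methoxy-4-(methoxymethoxy)phenyl]propan-2-yl}-6-methoxybenzoate | COc1cc([C@H](O)[C@H](CO)c2cccc(OC)c2C(=O)[O-])ccc1OCOC.[K+]
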